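Leave the feed alone. Each flask takes substrate at a steady rate for 20 h, and the coupling partner is there from the start.

| flask | substrate | coupling partner | remark | time |
|---|---|---|---|---|
| south-west | 0.050 M (fed, over 20 h) | 1.1 equiv | run made earlier |  |
| east | 0.050 M (fed, over 20 h) | 4.6 equiv | run made earlier |  |
| blue | 0.050 M (fed, over 20 h) | 2.00 equiv |  | 20 h |
| teal | 0.050 M (fed, over 20 h) | 0.330 equiv |  | 20 h |
| ochre | 0.050 M (fed, over 20 h) | 0.670 equiv |  | 20 h |
| grey | 0.050 M (fed, over 20 h) | 0.250 equiv |  | 20 h |
| green | 0.050 M (fed, over 20 h) | 4.00 equiv |  | 20 h |
| amber | 0.050 M (fed, over 20 h) | 1.00 equiv |  | 20 h |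

| run | time / h | target / % |
|---|---|---|
| south-west | 4.00 | 4.3 |
| south-west | 8.00 | 16.3 |
| south-west | 12.0 | 28.1 |
| south-west | 15.0 | 37.0 |
| south-west | 20.0 | 48.8 |
| east | 1.50 | 4.0 |
| east | 3.00 | 9.6 |
| east | 6.00 | 21.5 |
| east | 10.0 | 37.9 |
| east | 20.0 | 73.9 |

(scatter of a reading: 0.5 percentage points)

- percentages count the whole charge, also what has not yet gone in

- ranking by amount of target, in percent of the substrate charged, from high to low, at 20 h (blue / teal / ochre / grey / green / amber)
- the amount of target, in percent of the substrate charged of the flask you put first, at 20 h
- the amount of target, in percent of the substrate charged of the flask you put last, at 20 h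

I follow one fed molecule of substrate. Once feed and uptake balance, target trails the fed amount by the time a molecule stands, so the second east reading, 9.6 % at 3.00 h, gives 1.08 h. I call this the wait: the mean time a fed molecule stands before a partner takes it, its pseudo-first-order lifetime. With a scatter of 0.5 percentage points on that reading, it is a rough value.

I assume the wait goes inversely with the molarity of partner. Green, at 4.00 equiv, then waits 1.24 h. Standing substrate is the wait over the dosing time, so during the feed I expect 6.21 % of the charge standing in green.

The forecast ranks green > blue > amber > ochre > teal > grey. It gives 72.5 % (70.5 % to 74 %) for the first and 13.5 % (10.5 % to 17 %) for the last. Its ground is that “the fed substrate builds up and reacts first order in partner”. It reads the east lag as about 0.75 h where I read a wait of 1.08 h, so our two readings differ.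

The flasks stand green > blue > amber > ochre > teal > grey, with 72.5 % in green and 15.1 % in grey.

    substrate + coupling partner → target + by-product (k = 3.26 M⁻¹ h⁻¹)
    target ⇌ isomer of the product (K = 1.25, k = 0.0285 h⁻¹)

Green holds 8.36 % substrate at 10.0 h, against my 6.21 %. At 20.0 h substrate in green has a half-life of 1.4 h by the coupling, while target has a forward half-life of 24 h toward the isomer of the product, much longer, and green then holds 72.5 % target beside 17.9 % of that isomer. For a neighbour of green, at the same equivalents on 0.020 M of substrate, I reckon a wait of 3.10 h from the charged partner, which means 15.5 % standing; that neighbour holds 22 % substrate at 20.0 h and gives 63.3 % target.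

(All runs were computed for an exercise, and the scatter is random.)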